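## Structural features

Mollicellin A is a depsidone with four fused rings: benzene ring A, a seven-membered dioxepinone, benzene ring B, and a 2,2-dimethylpyran-4-one fused to ring B (a chroman-4-one). Rings A and B are joined twice: by a diaryl ether oxygen from ring A C2 to C6 of the chromanone, and by an ester from the carboxyl carbon on ring A C1 to the oxygen on C7. Ring A also carries a formyl group on C3 (between the ether oxygen and the C4 hydroxyl) and a methyl group on C6. Ring B is substituted everywhere but C8: C4a (ketone), C5 (methyl), C6 (O), C7 (O) and C8a (O1). There is no stereocentre, because C2 of the pyranone bears two methyl groups. The fragile parts are the aryl aldehyde (reducible, electrophilic towards enolates), the aryl ester of the dioxepinone (opened by alkoxides) and the chromanone (enolisable C3, retro-oxa-Michael opening in strong base). The real difficulty is regiochemical: three oxygens and an acyl carbon must sit in fixed order on ring B, the C6 and C7 oxygens must be told apart (ether versus ester), and the diaryl ether is ortho-substituted on all four sides. The key step uses the fact that the pyran oxygen (on C8a) and the ketone carbon (on C4a) sit on neighbouring ring B carbons, C4a next to the C5 methyl and C8a next to C8–H, so a C4a–C8a aryne can take up both from one molecule of 3-methylbut-2-enoic acid.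

## Logic of the disconnections

26 ⇒ 25. The cut is the ester C–O bond of the seven-membered ring (ring A carboxyl carbon to the oxygen on C7). In 25 the acid and the C7 hydroxyl are already held side by side by the diaryl ether, and no other hydroxyl can reach the carboxyl group intramolecularly. The gain is that the tetracycle becomes a flexible diaryl ether. The demand is activation of a di-ortho-substituted acid beside two free phenols, which calls for high dilution.

25 ⇒ 24. No skeletal bond is cut; only three O–C bonds to protecting groups are restored (a 4-methoxybenzyl ester and two methoxymethyl acetals). They are chosen to fall together to acid, to which the aldehyde, ketone and diaryl ether are indifferent. The gain is one deprotection step in place of three. The demand is that the cations released are trapped before they alkylate the electron-rich rings.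

24 ⇒ 17 + 23. The diaryl ether bond between the C6 oxygen and ring A C2 is cut. This carbon lies between a formyl and an ester group, the best site in the molecule for addition–elimination, and the cut gives two halves of similar size that are joined late. The demand is twofold: 23 needs a leaving group on C2, and 17 may offer only one free phenol, on C6, because the C7 hydroxyl is the more acidic and less hindered and would otherwise react first. The two ring B oxygens must therefore already differ in 16 and in 12.

23 ⇒ 22 ⇒ 20 ⇒ 19 ⇒ 18. On ring A three bonds are cut in turn: C1 to the ester carbon (carbonylation of a C–Br bond), C3 to the formyl carbon (lithiation of the C–H between fluorine and the acetal oxygen), and C1–Br (bromination para to the free hydroxyl). Each substituent is placed by the strongest director present at that stage, and a simple meta-disubstituted phenol remains. The demand is an order of events: the formyl group must enter before the ester, because an ortho-methyl benzoate would be deprotonated at its methyl group by the amide base.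

17 ⇒ 16. Only the O–benzyl bond on the C6 oxygen is restored. This gives a chromanone with no free hydroxyl, which is what the key step can deliver. The demand on the forward step is that it spares the acetal on the C7 oxygen and the ketone, which hydrogenolysis does.

16 ⇒ 12 + 13 (key disconnection). Three bonds are cut: C8a–O1, C4a–C4 and O1–C2. The ring oxygen and the acyl carbon are ortho to each other, so both trace back to the two carbons of an aryne and to the O and C(=O) atoms of 13. The gain is the whole pyranone, with its ketone at the final oxidation level and its gem-dimethyl carbon, from a five-carbon commercial acid. The demand is regiochemical: the oxygen of 13 must add to the aryne carbon remote from the methyl group.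

12 ⇒ 9 ⇒ 8. The C–Si and O–S bonds of 12 are cut, then the C–Br bond of 9. Silicon reaches carbon from the phenol oxygen by a 1,3-shift that needs a bromine ortho to the hydroxyl, and 8 has only one free ortho position. The gain is a plain phenol. The demand is that both ethers survive an alkyllithium and a sulfonylating agent at low temperature.

8 ⇒ 6 ⇒ 5 ⇒ 4. The C–O bond of the third ring oxygen is cut, by way of C–B and C–Br. The bromine is placed para to the free hydroxyl of 4, beside the methyl group, so the site of the future triflate is fixed by the strongest director in the ring and not by a choice between two ether groups. The gain is a catechol monoether. The demand is that the acetal goes on only after this bromination.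

4 ⇒ 2 ⇒ 1. The C7 oxygen is traced back to the formyl carbon of 1 through an aryl formate (C–C bond to the formyl carbon exchanged for C–O), and the benzyl group to the phenol of 1. Because the two catechol oxygens enter at different moments, they carry different groups without any selective mono-protection. The demand is clean aryl migration in the oxidation, which the ortho-alkoxy group favours.

## Other disconnections considered

Alternative 1: The cut runs through the ester C–O bond on C7 and the ring A bond C1–C6, so ring A unrolls into a linear triketo ester and then into the dioxinone 2,2-dimethyl-6-(2,4-dioxopentyl)-4H-1,3-dioxin-4-one A1 and the phenol 6-bromo-7-hydroxy-2,2,5-trimethylchroman-4-one A2. In the forward sense, heating A1 with A2 would release the acylketene 3,5,7-trioxooct-1-en-1-one A3 by cycloreversion. A3 would acylate the C7 phenol of A2 to give 6-bromo-2,2,5-trimethyl-4-oxochroman-7-yl 3,5,7-trioxooctanoate A4. Mild base and then acid would fold A4 by a C2-to-C7 aldol reaction and dehydration into 6-bromo-2,2,5-trimethyl-4-oxochroman-7-yl 2,4-dihydroxy-6-methylbenzoate A5.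
- In its favour: the ring A substitution pattern arises with no aromatic substitution or organolithium step, and the ester forms under neutral conditions and only on C7, since C6 of A2 carries bromine.
- Against it here: A5 has neither the diaryl ether nor the formyl group. The ether would have to be closed by an intramolecular Ullmann coupling (CuI, Cs2CO3) of a hydrogen-bonded phenol onto a bromide flanked by methyl and acyloxy groups, under basic conditions that endanger the aryl ester. Formylation would come last and would have to choose ring A C3 over C5 and over C8 of ring B. A4 is also an activated aryl ester, so enolate attack on the ester carbonyl with loss of the phenoxide competes with the aldol. A2 needs the same oxygen and acyl pattern on ring B as 17 plus a bromine beside the C5 methyl.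
- Comparison: on structure it is the better plan for ring A (one flask, full regiocontrol) and equal in convergence. On mechanism the capture of A3 is at least as reliable as the aryne step and needs no steric preference, but the late ether closure and formylation are weaker than substitution on 23 followed by lactonisation. On step economy the two plans come out about equal, because A1 must itself be made and two bond-forming steps follow A5.

Alternative 2: The cut removes the ring A bonds C1–C2, C3–C4 and C5–C6, so ring A and the dioxepinone dissolve into the diyne 6-[(3,3-diethoxyprop-1-yn-1-yl)oxy]-2,2,5-trimethyl-4-oxochroman-7-yl but-2-ynoate A6 and ethoxyacetylene A7. The cationic monovalent rhodium complex [Rh(cod)2]BF4 with BINAP would cyclotrimerise A6 with A7 to mollicellin A ethyl ether diethyl acetal A8. Hydrolysis of the acetal of A8 and cleavage of its aryl ethyl ether (BCl3, assisted by the neighbouring formyl group) would then give the target.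
- In its favour: two rings and three C–C bonds in one step, aldehyde and phenol arriving masked in A8, and both C–O links made beforehand as simple O-functionalisations.
- Against it here: the aryl ynol ether of A6 on the hindered C6 oxygen is hard to prepare in the presence of the ketone and the ynoate. The two alkynes of A6 are linked by five atoms, so the metallacycle must close a seven-membered ring and homo-oligomerisation of A7 can win. The orientation of A7 is not set by the tether, and the wrong one puts the ethoxy group on C5. A chiral bisphosphine has no function, as no stereo-element is formed.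
- Comparison: on step economy it is the better plan on paper, since A8 stands two deprotections from the target. On structure it is equal, since A6 needs the same distinction between the C6 and C7 oxygens that 17 provides. On mechanism it is less certain: it depends on two uncontrolled selectivities, whereas each bond-forming event of the chosen plan has a close precedent.

Alternative 3: The cut removes the ring A bonds C2–C3 and C1–C6, leading to the pyrone 3-(dimethoxymethyl)-4-methoxy-6-methyl-2H-pyran-2-one A9 and the ynoate methyl 3-[(7-benzyloxy-2,2,5-trimethyl-4-oxochroman-6-yl)oxy]prop-2-ynoate A10. Heating A9 with A10 would bring about a [4+2] cycloaddition followed by loss of the lactone bridge, giving methyl 2-[(7-benzyloxy-2,2,5-trimethyl-4-oxochroman-6-yl)oxy]-3-(dimethoxymethyl)-4-methoxy-6-methylbenzoate A11.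
- In its favour: the ether oxygen is attached before ring A exists, so no hindered substitution is needed. The polarisation matches (nucleophilic C3 of A9 with the oxygen-bearing alkyne carbon of A10), and the aldehyde arrives masked.
- Against it here: the reacting terminus C3 of A9 is fully substituted by a bulky acetal and the alkyne of A10 is deactivated by its aryloxy donor, so high temperatures are expected. A10 is an activated alkynyl ether that adds nucleophiles readily and is hard to make from a hindered phenol. A11 needs acetal hydrolysis, demethylation, cleavage of a doubly flanked methyl ester, debenzylation and lactonisation.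
- Comparison: on structure it is equal, and the ring B part of A10 is a close relative of 17, so the aryne step would serve this plan as well. On mechanism it is better in avoiding a Meisenheimer adduct at a crowded carbon, but worse in the steric mismatch between A9 and A10 in the cycloaddition. On step economy it is worse, with about five steps after A11 against two after 24.

Key step: step 8

Remark: ring B is numbered as a chromanone (O1, C2, C3, C4, C4a, C5 to C8, C8a) and ring A as a benzoate (C1 carries the carboxyl carbon). The connectivity of the key step has been followed atom by atom from 12 to 16 and from 16 to 26 and is consistent. The two ether groups of 12 are chosen to differ (benzyl on the future C6 oxygen, methoxymethyl on the future C7 oxygen), so that the C6 phenol can later be freed alone. Compounds 1, 13 and 18 are taken to be commercial.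

Step 1
Reactants: 1 2-hydroxy-3-methylbenzaldehyde
Product: 2 2-(benzyloxy)-3-methylbenzaldehyde
Conditions: BnBr, K2CO3, DMF, 60 °C
Reagents that add atoms: benzyl bromide, BrCc1ccccc1
Why: Williamson ether synthesis on the only hydroxyl; the benzyl group sits on the oxygen next to the methyl group (future C6–O) and is the one later removed alone by hydrogenolysis.

Step 2
Reactants: 2 2-(benzyloxy)-3-methylbenzaldehyde
Product: 4 2-(benzyloxy)-3-methylphenol, via aryl formate 3 (not isolated)
Conditions: mCPBA, CH2Cl2, 0 °C to rt; aq. NaHCO3 wash, solvent exchange; then K2CO3 (cat.), MeOH, rt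
Reagents that add atoms: 3-chloroperoxybenzoic acid (mCPBA), OOC(=O)c1cccc(Cl)c1
Why: Baeyer–Villiger (Dakin-type) oxidation: the electron-rich ortho-alkoxyaryl group migrates in preference to hydride, and the crude formate 3, freed of 3-chlorobenzoic acid by the wash, is methanolysed by catalytic base. The future C7 oxygen is thus introduced free and distinct from the benzylated one.

Step 3
Reactants: 4 2-(benzyloxy)-3-methylphenol
Product: 5 2-(benzyloxy)-4-bromo-3-methylphenol
Conditions: NBS, MeCN, –20 to 0 °C
Reagents that add atoms: N-bromosuccinimide, O=C1CCC(=O)N1Br
Why: Electrophilic aromatic bromination; the free hydroxyl is the strongest director and its para position (beside the methyl group) is open, whereas the doubly flanked benzyloxy group is twisted and directs weakly.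

Step 4
Reactants: 5 2-(benzyloxy)-4-bromo-3-methylphenol
Product: 6 2-(benzyloxy)-4-bromo-1-(methoxymethoxy)-3-methylbenzene
Conditions: MOMCl, i-Pr2NEt, CH2Cl2, 0 °C to rt
Reagents that add atoms: chloromethyl methyl ether, COCCl
Why: O-alkylation of the phenol; the acetal masks the future C7 oxygen through the organolithium, fluoride and hydrogenolysis steps and is removed only by acid near the end.

Step 5
Reactants: 6 2-(benzyloxy)-4-bromo-1-(methoxymethoxy)-3-methylbenzene
Product: 8 3-(benzyloxy)-4-(methoxymethoxy)-2-methylphenol, via arylboronate 7 (not isolated)
Conditions: n-BuLi, THF, –78 °C; B(OMe)3, –78 °C to rt; then H2O2, NaOH (aq), 0 °C to rt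
Reagents that add atoms: hydrogen peroxide, OO (trimethyl borate, COB(OC)OC, supplies the boron of 7 only)
Why: Bromine–lithium exchange, borylation and boronate oxidation (1,2-aryl shift from boron to oxygen) replace bromine by hydroxyl at a fixed position; both ethers are inert to n-BuLi at –78 °C and to alkaline peroxide.

Step 6
Reactants: 8 3-(benzyloxy)-4-(methoxymethoxy)-2-methylphenol
Product: 9 3-(benzyloxy)-6-bromo-4-(methoxymethoxy)-2-methylphenol
Conditions: NBS, i-Pr2NH (cat.), CH2Cl2, –20 °C
Reagents that add atoms: N-bromosuccinimide, O=C1CCC(=O)N1Br
Why: Ortho-bromination of a phenol; the single free ortho position is also para to the benzyloxy group, so bromine enters at the carbon that becomes the silylated aryne carbon.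

Step 7
Reactants: 9 3-(benzyloxy)-6-bromo-4-(methoxymethoxy)-2-methylphenol
Product: 12 3-(benzyloxy)-4-(methoxymethoxy)-2-methyl-6-(trimethylsilyl)phenyl trifluoromethanesulfonate, via aryl silyl ether 10 (not isolated), via lithium silylphenoxide 11 (not isolated)
Conditions: HMDS, THF, 65 °C, then evaporation; n-BuLi, THF, –78 °C; Tf2O, –78 to 0 °C
Reagents that add atoms: hexamethyldisilazane, C[Si](C)(C)N[Si](C)(C)C; trifluoromethanesulfonic anhydride, O=S(=O)(OS(=O)(=O)C(F)(F)F)C(F)(F)F
Why: O-silylation, bromine–lithium exchange and anionic 1,3 O-to-C silyl shift (retro-Brook rearrangement) give phenoxide 11, which is triflated in the same flask; this is the standard route to ortho-silylaryl triflates.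

Step 8
Reactants: 12 3-(benzyloxy)-4-(methoxymethoxy)-2-methyl-6-(trimethylsilyl)phenyl trifluoromethanesulfonate; 13 3-methylbut-2-enoic acid
Product: 16 6-(benzyloxy)-7-(methoxymethoxy)-2,2,5-trimethylchroman-4-one, via aryne 14 (not isolated), via hydroxyaryl enone 15 (not isolated)
Conditions: CsF (4 equiv), THF, 125 °C, sealed tube
Reagents that add atoms: none
Why: Fluoride removes the silyl group of 12 and triflate leaves, giving aryne 14, whose triple bond joins the future C4a and C8a. The cesium carboxylate of 13 adds through oxygen to the aryne carbon beside C8–H, and the resulting aryl anion, on the carbon beside the methyl group, attacks the neighbouring ester carbonyl through a four-membered transition state (1,3 O-to-C acyl shift of the anionic Fries type) to give the phenoxide of 15. The phenoxide then closes the pyranone by 6-endo-trig oxa-Michael addition to the β,β-dimethyl enone, so the aryl C–O, aryl C–C(=O) and O1–C2 bonds form in one flask and the ketone arrives at its final oxidation level. The closest known reaction type is the fluoride-induced insertion of arynes into the C–O bond of carboxylic acids, which gives ortho-hydroxyaryl ketones and, with α,β-unsaturated acids, chroman-4-ones in one pot. No stereocentre is formed, since C2 carries two methyl groups. The selectivity needed is regiochemical: the two ether oxygens stand meta and para to the aryne carbons in opposite senses and nearly cancel, so the preference for attack remote from the methyl group rests on steric shielding by that methyl group, buttressed by the benzyloxy group beside it; it is expected to be moderate, and the isomeric chromanone would be removed by chromatography. A slight excess of 12 over 13 and the high temperature are chosen so that acyl transfer outruns protonation of the aryl anion.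

Step 9
Reactants: 16 6-(benzyloxy)-7-(methoxymethoxy)-2,2,5-trimethylchroman-4-one
Product: 17 6-hydroxy-7-(methoxymethoxy)-2,2,5-trimethylchroman-4-one
Conditions: H2 (1 atm), 10% Pd/C, EtOAc, rt
Reagents that add atoms: none
Why: Hydrogenolysis of the aryl benzyl ether; the acetal and the electron-rich aryl ketone are untouched, so only the C6 phenol is released and no selective mono-protection of a catechol is needed.

Step 10
Reactants: 18 3-fluoro-5-methylphenol
Product: 19 4-bromo-3-fluoro-5-methylphenol
Conditions: NBS, MeCN, 0 °C
Reagents that add atoms: N-bromosuccinimide, O=C1CCC(=O)N1Br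
Why: Electrophilic bromination para to the hydroxyl, between fluorine and methyl, the usual site for a 3,5-disubstituted phenol with NBS in MeCN.

Step 11
Reactants: 19 4-bromo-3-fluoro-5-methylphenol
Product: 20 2-bromo-1-fluoro-5-(methoxymethoxy)-3-methylbenzene
Conditions: MOMCl, i-Pr2NEt, CH2Cl2, 0 °C to rt
Reagents that add atoms: chloromethyl methyl ether, COCCl
Why: O-alkylation of the phenol; the acetal protects the oxygen and also directs the lithiation that follows.

Step 12
Reactants: 20 2-bromo-1-fluoro-5-(methoxymethoxy)-3-methylbenzene
Product: 22 3-bromo-2-fluoro-6-(methoxymethoxy)-4-methylbenzaldehyde, via aryllithium 21 (not isolated)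
Conditions: LiN(i-Pr)2, THF, –78 °C; DMF, –78 °C; AcOH, –78 °C to rt
Reagents that add atoms: N,N-dimethylformamide, CN(C)C=O
Why: Directed ortho-lithiation: the C–H flanked by fluorine and the acetal oxygen is by far the most acidic, and the amide base does not exchange the aryl bromide at –78 °C. Formylation of 21 with DMF gives the aldehyde before any ester is present, so no benzylic deprotonation can compete.

Step 13
Reactants: 22 3-bromo-2-fluoro-6-(methoxymethoxy)-4-methylbenzaldehyde
Product: 23 4-methoxybenzyl 2-fluoro-3-formyl-4-(methoxymethoxy)-6-methylbenzoate
Conditions: Pd(OAc)2 (3 mol %), Xantphos, CO (1 atm), 4-methoxybenzyl alcohol, Et3N, toluene, 90 °C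
Reagents that add atoms: carbon monoxide, [C-]#[O+]; 4-methoxybenzyl alcohol, COc1ccc(CO)cc1
Why: Palladium-catalysed alkoxycarbonylation of an aryl bromide (oxidative addition to zerovalent palladium, CO insertion, alcoholysis of the acylpalladium); the aldehyde is tolerated and the ester arrives directly as an acid-labile 4-methoxybenzyl ester.

Step 14
Reactants: 17 6-hydroxy-7-(methoxymethoxy)-2,2,5-trimethylchroman-4-one; 23 4-methoxybenzyl 2-fluoro-3-formyl-4-(methoxymethoxy)-6-methylbenzoate
Product: 24 4-methoxybenzyl 3-formyl-4-(methoxymethoxy)-2-{[7-(methoxymethoxy)-2,2,5-trimethyl-4-oxochroman-6-yl]oxy}-6-methylbenzoate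
Conditions: Cs2CO3, DMF, 50 °C
Reagents that add atoms: none
Why: Nucleophilic aromatic substitution (addition–elimination): the fluorine-bearing carbon of 23 is flanked by formyl and ester groups that stabilise the Meisenheimer adduct. Phenol 17 has a single free hydroxyl, on C6, so the ether can form only there, and the carbonate base is too weak to enolise C3 to a useful extent.

Step 15
Reactants: 24 4-methoxybenzyl 3-formyl-4-(methoxymethoxy)-2-{[7-(methoxymethoxy)-2,2,5-trimethyl-4-oxochroman-6-yl]oxy}-6-methylbenzoate
Product: 25 3-formyl-4-hydroxy-2-[(7-hydroxy-2,2,5-trimethyl-4-oxochroman-6-yl)oxy]-6-methylbenzoic acid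
Conditions: TFA–CH2Cl2 (1:3), anisole (10 equiv), H2O (5 equiv), 0 °C to rt
Reagents that add atoms: none
Why: Acidolysis: TFA cleaves both acetals and the 4-methoxybenzyl ester in one operation, anisole trapping the benzylic cation, while the aldehyde, ketone and diaryl ether are stable to acid.

Step 16
Reactants: 25 3-formyl-4-hydroxy-2-[(7-hydroxy-2,2,5-trimethyl-4-oxochroman-6-yl)oxy]-6-methylbenzoic acid
Product: 26 mollicellin A
Conditions: DCC, DMAP (cat.), THF–CH2Cl2 (0.005 M), rt
Reagents that add atoms: none
Why: Carbodiimide lactonisation (Steglich type): the C7 phenol is held beside the activated carboxyl by the diaryl ether, so seven-membered ring closure should be favoured at high dilution over intermolecular acylation of the remote, hydrogen-bonded ring A phenol.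

Compound list

1 | 2-hydroxy-3-methylbenzaldehyde | Cc1cccc(C=O)c1O | starting material
2 | 2-(benzyloxy)-3-methylbenzaldehyde | Cc1cccc(C=O)c1OCc1ccccc1 | intermediate
3 | 2-(benzyloxy)-3-methylphenyl formate | Cc1cccc(OC=O)c1OCc1ccccc1 | intermediate
4 | 2-(benzyloxy)-3-methylphenol | Cc1cccc(O)c1OCc1ccccc1 | intermediate
5 | 2-(benzyloxy)-4-bromo-3-methylphenol | Cc1c(Br)ccc(O)c1OCc1ccccc1 | intermediate
6 | 2-(benzyloxy)-4-bromo-1-(methoxymethoxy)-3-methylbenzene | Cc1c(Br)ccc(OCOC)c1OCc1ccccc1 | intermediate
7 | dimethyl [3-(benzyloxy)-4-(methoxymethoxy)-2-methylphenyl]boronate | COB(OC)c1ccc(OCOC)c(OCc2ccccc2)c1C | intermediate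
8 | 3-(benzyloxy)-4-(methoxymethoxy)-2-methylphenol | Cc1c(O)ccc(OCOC)c1OCc1ccccc1 | intermediate
9 | 3-(benzyloxy)-6-bromo-4-(methoxymethoxy)-2-methylphenol | Cc1c(O)c(Br)cc(OCOC)c1OCc1ccccc1 | intermediate
10 | [3-(benzyloxy)-6-bromo-4-(methoxymethoxy)-2-methylphenoxy]trimethylsilane | Cc1c(O[Si](C)(C)C)c(Br)cc(OCOC)c1OCc1ccccc1 | intermediate
11 | lithium 3-(benzyloxy)-4-(methoxymethoxy)-2-methyl-6-(trimethylsilyl)phenolate | [Li+].Cc1c([O-])c([Si](C)(C)C)cc(OCOC)c1OCc1ccccc1 | intermediate
12 | 3-(benzyloxy)-4-(methoxymethoxy)-2-methyl-6-(trimethylsilyl)phenyl trifluoromethanesulfonate | Cc1c(OS(=O)(=O)C(F)(F)F)c([Si](C)(C)C)cc(OCOC)c1OCc1ccccc1 | intermediate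
13 | 3-methylbut-2-enoic acid | CC(C)=CC(=O)O | starting material
14 | 4-(benzyloxy)-5-(methoxymethoxy)-3-methyl-1,2-didehydrobenzene | CC1=C(OCc2ccccc2)C(OCOC)=CC#C1 | intermediate
15 | 1-[3-(benzyloxy)-6-hydroxy-4-(methoxymethoxy)-2-methylphenyl]-3-methylbut-2-en-1-one | CC(C)=CC(=O)c1c(C)c(OCc2ccccc2)c(OCOC)cc1O | intermediate
16 | 6-(benzyloxy)-7-(methoxymethoxy)-2,2,5-trimethylchroman-4-one | CC1(C)CC(=O)c2c(C)c(OCc3ccccc3)c(OCOC)cc2O1 | intermediate
17 | 6-hydroxy-7-(methoxymethoxy)-2,2,5-trimethylchroman-4-one | CC1(C)CC(=O)c2c(C)c(O)c(OCOC)cc2O1 | intermediate
18 | 3-fluoro-5-methylphenol | Cc1cc(O)cc(F)c1 | starting material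
19 | 4-bromo-3-fluoro-5-methylphenol | Cc1cc(O)cc(F)c1Br | intermediate
20 | 2-bromo-1-fluoro-5-(methoxymethoxy)-3-methylbenzene | Cc1cc(OCOC)cc(F)c1Br | intermediate
21 | [3-bromo-2-fluoro-6-(methoxymethoxy)-4-methylphenyl]lithium | Cc1cc(OCOC)c([Li])c(F)c1Br | intermediate
22 | 3-bromo-2-fluoro-6-(methoxymethoxy)-4-methylbenzaldehyde | Cc1cc(OCOC)c(C=O)c(F)c1Br | intermediate
23 | 4-methoxybenzyl 2-fluoro-3-formyl-4-(methoxymethoxy)-6-methylbenzoate | Cc1cc(OCOC)c(C=O)c(F)c1C(=O)OCc1ccc(OC)cc1 | intermediate
24 | 4-methoxybenzyl 3-formyl-4-(methoxymethoxy)-2-{[7-(methoxymethoxy)-2,2,5-trimethyl-4-oxochroman-6-yl]oxy}-6-methylbenzoate | Cc1cc(OCOC)c(C=O)c(Oc2c(OCOC)cc3OC(C)(C)CC(=O)c3c2C)c1C(=O)OCc1ccc(OC)cc1 | intermediate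
25 | 3-formyl-4-hydroxy-2-[(7-hydroxy-2,2,5-trimethyl-4-oxochroman-6-yl)oxy]-6-methylbenzoic acid | Cc1cc(O)c(C=O)c(Oc2c(O)cc3OC(C)(C)CC(=O)c3c2C)c1C(=O)O | intermediate
26 | mollicellin A | Cc1cc(O)c(C=O)c2c1C(=O)Oc1cc3c(c(C)c1O2)C(=O)CC(C)(C)O3 | target

Total step count: 16 (steps 1 to 9 for the ring B half, steps 10 to 13 for the ring A half, steps 14 to 16 after their union). Longest linear sequence: 12 steps (1 to 9, then 14 to 16).

Least certain steps

Step 8 (key step). The carboxylate may add to the aryne carbon beside the methyl group, since only a steric preference discriminates the two carbons, and the aryl anion may be protonated before the acyl group has moved to carbon. Fallback, setting out from 6 and returning at 16: bromine–lithium exchange and carboxylation (n-BuLi, THF, –78 °C; CO2) would give 3-(benzyloxy)-4-(methoxymethoxy)-2-methylbenzoic acid F1. Carboxylate-directed ortho C–H hydroxylation by divalent palladium (Pd(OAc)2, KOAc, benzoquinone, O2, DMA, 115 °C), with only one ortho C–H available, would give 3-(benzyloxy)-6-hydroxy-4-(methoxymethoxy)-2-methylbenzoic acid F2. Excess MeLi would convert the acid into 1-[3-(benzyloxy)-6-hydroxy-4-(methoxymethoxy)-2-methylphenyl]ethan-1-one F3, and Kabbe condensation of this ketone with acetone and pyrrolidine would close the pyranone to 16. The acyl carbon is then placed by the bromine of 6 and the oxygen by the carboxylate, so no aryne regiochemistry is involved. The number of steps from 6 is the same as in the main route, but the pyranone is then built stepwise and the C–H hydroxylation must be carried out on a crowded, electron-rich benzoic acid.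

Step 14. Addition–elimination may be slow, because the electrophilic carbon and the phenoxide are each flanked on both sides. Base-induced side processes (condensation of the C3 enolate with the aldehyde, hydrolytic loss of fluoride) could then overtake it. Fallback, setting out from 17 and 22 and returning at 24: the same substitution with the smaller, ester-free aldehyde 22 (K2CO3, DMF, 90 °C) would give 3-bromo-6-(methoxymethoxy)-2-{[7-(methoxymethoxy)-2,2,5-trimethyl-4-oxochroman-6-yl]oxy}-4-methylbenzaldehyde F4. The ester would then be installed by palladium-catalysed alkoxycarbonylation with 4-methoxybenzyl alcohol (conditions of step 13), giving 24.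

Step 13. Oxidative addition at a bromide flanked by fluorine and methyl may be slow, and the alcohol may displace the activated fluorine under the basic conditions. Fallback, setting out from 22 and returning at 23: the aldehyde would be masked in the flask as its lithium morpholide adduct (–78 °C). Bromine–lithium exchange with n-BuLi and quenching with CO2, followed by acidic work-up, would give 2-fluoro-3-formyl-4-(methoxymethoxy)-6-methylbenzoic acid F5. O-alkylation of the carboxylate with 4-methoxybenzyl chloride and K2CO3 in DMF would give 23.

Step 16. The hindered O-acylisourea may rearrange to an N-acylurea, or a free phenol may be acylated intermolecularly, before the seven-membered ring closes. Fallback, setting out from 17 and 22 and returning at 26: the substitution described under step 14 would give 3-bromo-6-(methoxymethoxy)-2-{[7-(methoxymethoxy)-2,2,5-trimethyl-4-oxochroman-6-yl]oxy}-4-methylbenzaldehyde F4, and both of its acetals would be removed (HCl, MeOH, 40 °C) to give 3-bromo-6-hydroxy-2-[(7-hydroxy-2,2,5-trimethyl-4-oxochroman-6-yl)oxy]-4-methylbenzaldehyde F6. Palladium-catalysed intramolecular aryloxycarbonylation (Pd(OAc)2, Xantphos, CO, Et3N, toluene, 100 °C) would then form the lactone, the acylpalladium being captured by the neighbouring C7 phenol. This makes the ester carbon and the ring in one step and needs no acid activation.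

## Further compounds

F1 | step 8 | 3-(benzyloxy)-4-(methoxymethoxy)-2-methylbenzoic acid | Cc1c(C(=O)O)ccc(OCOC)c1OCc1ccccc1
F2 | step 8 | 3-(benzyloxy)-6-hydroxy-4-(methoxymethoxy)-2-methylbenzoic acid | Cc1c(C(=O)O)c(O)cc(OCOC)c1OCc1ccccc1
F3 | step 8 | 1-[3-(benzyloxy)-6-hydroxy-4-(methoxymethoxy)-2-methylphenyl]ethan-1-one | CC(=O)c1c(C)c(OCc2ccccc2)c(OCOC)cc1O
F4 | step 14 | 3-bromo-6-(methoxymethoxy)-2-{[7-(methoxymethoxy)-2,2,5-trimethyl-4-oxochroman-6-yl]oxy}-4-methylbenzaldehyde | Cc1cc(OCOC)c(C=O)c(Oc2c(OCOC)cc3OC(C)(C)CC(=O)c3c2C)c1Br
F5 | step 13 | 2-fluoro-3-formyl-4-(methoxymethoxy)-6-methylbenzoic acid | Cc1cc(OCOC)c(C=O)c(F)c1C(=O)O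
F6 | step 16 | 3-bromo-6-hydroxy-2-[(7-hydroxy-2,2,5-trimethyl-4-oxochroman-6-yl)oxy]-4-methylbenzaldehyde | Cc1cc(O)c(C=O)c(Oc2c(O)cc3OC(C)(C)CC(=O)c3c2C)c1Br
A1 | alternative 1 | 2,2-dimethyl-6-(2,4-dioxopentyl)-4H-1,3-dioxin-4-one | CC(=O)CC(=O)CC1=CC(=O)OC(C)(C)O1
A2 | alternative 1 | 6-bromo-7-hydroxy-2,2,5-trimethylchroman-4-one | CC1(C)CC(=O)c2c(C)c(Br)c(O)cc2O1
A3 | alternative 1 | 3,5,7-trioxooct-1-en-1-one | CC(=O)CC(=O)CC(=O)C=C=O
A4 | alternative 1 | 6-bromo-2,2,5-trimethyl-4-oxochroman-7-yl 3,5,7-trioxooctanoate | CC(=O)CC(=O)CC(=O)CC(=O)Oc1cc2OC(C)(C)CC(=O)c2c(C)c1Br
A5 | alternative 1 | 6-bromo-2,2,5-trimethyl-4-oxochroman-7-yl 2,4-dihydroxy-6-methylbenzoate | Cc1cc(O)cc(O)c1C(=O)Oc1cc2OC(C)(C)CC(=O)c2c(C)c1Br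
A6 | alternative 2 | 6-[(3,3-diethoxyprop-1-yn-1-yl)oxy]-2,2,5-trimethyl-4-oxochroman-7-yl but-2-ynoate | CC#CC(=O)Oc1cc2OC(C)(C)CC(=O)c2c(C)c1OC#CC(OCC)OCC
A7 | alternative 2 | ethoxyacetylene | CCOC#C
A8 | alternative 2 | mollicellin A ethyl ether diethyl acetal | Cc1cc(OCC)c(C(OCC)OCC)c2c1C(=O)Oc1cc3c(c(C)c1O2)C(=O)CC(C)(C)O3
A9 | alternative 3 | 3-(dimethoxymethyl)-4-methoxy-6-methyl-2H-pyran-2-one | COC(OC)c1c(OC)cc(C)oc1=O
A10 | alternative 3 | methyl 3-[(7-benzyloxy-2,2,5-trimethyl-4-oxochroman-6-yl)oxy]prop-2-ynoate | COC(=O)C#COc1c(OCc2ccccc2)cc2OC(C)(C)CC(=O)c2c1C
A11 | alternative 3 | methyl 2-[(7-benzyloxy-2,2,5-trimethyl-4-oxochroman-6-yl)oxy]-3-(dimethoxymethyl)-4-methoxy-6-methylbenzoate | Cc1cc(OC)c(C(OC)OC)c(Oc2c(OCc3ccccc3)cc3OC(C)(C)CC(=O)c3c2C)c1C(=O)OC
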